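**Plan**
1. The target is read with every unit (2R,3S). Rings A/C/B are the top catechin (aromatic, pyran, catechol), D/F/E the middle gallocatechin, G/I/H the bottom gallocatechin.
2. Retrosynthesis: cut C4 (ring C)–C8 (ring D) to a top catechin C4 electrophile and a gallocatechin dimer, then cut C4 (ring F)–C8 (ring G) to two gallocatechin monomers.
3. Enabling feature: C4 of each pyran ring is benzylic to a 1,3,5-trioxygenated ring (O5 ortho, O7 para, O1 ortho), so a C4–O bond ionises to a stabilised cation. C8 of ring D lies between O1 and O7 and is the most nucleophilic, least crowded aryl C–H of the dimer.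
4. Forward: benzylate both flavan-3-ols, oxidise C4–H to a C4 ether (activating group), join rings D–F to rings G–I, then join the top unit, which carries a 3-O-acetyl participating group and an 8-bromo cap. Acetates, benzyl ethers and bromine leave in the last two steps.
5. Stereochemistry: C2 and C3 of all units come from (+)-catechin and (+)-gallocatechin. Both C4 centres are set 3,4-trans (4α) by arene attack anti to the β-face acetoxonium ion formed from the 3-O-acetyl group.

Key step: step 9

Remark: (+)-catechin and (+)-gallocatechin, both (2R,3S), are taken as purchasable chiral-pool materials.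

**Step 1**
Reactants: 1 (+)-catechin; 2 benzyl bromide
Product: 3 5,7,3',4'-tetra-O-benzyl-(+)-catechin
Conditions: BnBr (4.4 equiv), K2CO3, DMF, 0 °C → rt, Ar
Reagents that add atoms: benzyl bromide, BrCc1ccccc1
Why: Williamson etherification, in which K2CO3 deprotonates only the four phenols, so the secondary C3–OH should stay free and C2/C3 are untouched.

**Step 2**
Reactants: 3 5,7,3',4'-tetra-O-benzyl-(+)-catechin; 4 N-bromosuccinimide
Product: 5 8-bromo-5,7,3',4'-tetra-O-benzylcatechin
Conditions: NBS (1.05 equiv), CH2Cl2, −78 °C → rt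
Reagents that add atoms: N-bromosuccinimide, O=C1CCC(=O)N1Br
Why: Electrophilic aromatic bromination should occur at C8 of ring A (between O1 and 7-OBn) rather than at C6 (between two benzyloxy groups), and the bromine then serves as the C8 cap.

**Step 3**
Reactants: 5 8-bromo-5,7,3',4'-tetra-O-benzylcatechin; 6 2-ethoxyethanol
Product: 7 (2R,3S,4S)-8-bromo-5,7,3',4'-tetra-O-benzyl-4-(2-ethoxyethoxy)catechin (4β ether, cis to the 3-OH)
Conditions: DDQ (2 equiv), EtOCH2CH2OH (5 equiv), CH2Cl2, rt
Reagents that add atoms: 2-ethoxyethanol, CCOCCO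
Why: DDQ-mediated benzylic oxidation (hydride abstraction from C4 to the ring-A-stabilised cation, trapped by the alcohol) should install the C4 leaving group, expected cis to the free 3-OH; the C4 configuration is erased in step 9.

**Step 4**
Reactants: 7 the 4-(2-ethoxyethoxy) alcohol; 8 acetic anhydride
Product: 9 (2R,3S,4S)-3-O-acetyl-8-bromo-5,7,3',4'-tetra-O-benzyl-4-(2-ethoxyethoxy)catechin
Conditions: Ac2O, pyridine, DMAP (cat.), rt
Reagents that add atoms: acetic anhydride, CC(=O)OC(C)=O
Why: DMAP-catalysed esterification of the secondary 3-OH should give the acetate that acts as participating group in step 9, with no stereocentre changed.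

**Step 5**
Reactants: 10 (+)-gallocatechin; 2 benzyl bromide
Product: 11 5,7,3',4',5'-penta-O-benzyl-(+)-gallocatechin
Conditions: BnBr (5.5 equiv), K2CO3, degassed DMF, 0 °C → rt, Ar
Reagents that add atoms: benzyl bromide, BrCc1ccccc1
Why: Williamson etherification under argon should benzylate the five phenols of the oxidation-prone pyrogallol and phloroglucinol rings and leave the C3–OH free.

**Step 6**
Reactants: 11 5,7,3',4',5'-penta-O-benzyl-(+)-gallocatechin; 6 2-ethoxyethanol
Product: 12 (2R,3S,4S)-5,7,3',4',5'-penta-O-benzyl-4-(2-ethoxyethoxy)gallocatechin (4β ether)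
Conditions: DDQ (1.5 equiv), EtOCH2CH2OH (5 equiv), CH2Cl2, rt
Reagents that add atoms: 2-ethoxyethanol, CCOCCO
Why: DDQ-mediated benzylic oxidation at C4 of ring F, as in step 3, should give the C4 ether; the configuration of this centre is lost again in step 8.

**Step 7**
Reactants: 12 the 4-(2-ethoxyethoxy) alcohol; 8 acetic anhydride
Product: 13 (2R,3S,4S)-3-O-acetyl-5,7,3',4',5'-penta-O-benzyl-4-(2-ethoxyethoxy)gallocatechin
Conditions: Ac2O, pyridine, DMAP (cat.), rt
Reagents that add atoms: acetic anhydride, CC(=O)OC(C)=O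
Why: DMAP-catalysed esterification should install the participating 3-O-acetyl group without touching the acid-labile C4 ether.

**Step 8**
Reactants: 13 the gallocatechin C4 electrophile; 11 5,7,3',4',5'-penta-O-benzyl-(+)-gallocatechin
Product: 14 3-O-acetyl-5,7,3',4',5'-penta-O-benzylgallocatechin-(4α→8)-5,7,3',4',5'-penta-O-benzylgallocatechin
Conditions: 13 (1 equiv), 11 (3 equiv, excess recovered), Me3SiOTf (0.1 equiv), CH2Cl2, 4 Å MS, −78 °C; Et3N quench
Reagents that add atoms: none
Why: Lewis-acid-catalysed SN1 Friedel–Crafts alkylation, in which the C4 cation of 13 is shielded on the β face by the acetoxonium ion and C8 of ring G of excess 11 attacks from the α face, should set the new C4 centre 3,4-trans while the excess nucleophile suppresses chain growth.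

**Step 9**
Reactants: 9 the bromo-capped catechin C4 electrophile; 14 the gallocatechin dimer
Product: 15 benzylated 8-bromo trimer diacetate
Conditions: 14 (1.0 equiv), 9 (1.3 equiv), Me3SiOTf (0.2 equiv), CH2Cl2, 4 Å MS, −78 → −30 °C; Et3N quench
Reagents that add atoms: none
Why: Me3SiOTf ionises the C4–O bond of 9 to a flavan-4-yl cation delocalised over ring A onto O5, O7 and O1, which the 3-O-acetyl carbonyl captures as a cis-fused 1,3-dioxolan-2-ylium ion on the β face; C8 of ring D of 14 then attacks C4 from the α face and rearomatises by loss of a proton (SN1 Friedel–Crafts alkylation). The closest known reaction type is the Lewis-acid-catalysed condensation of 4-alkoxyflavan-3-ol electrophiles with benzylated flavan-3-ol nucleophiles. No ring is closed; the only ring formed, the dioxolanylium, is transient and reopens to the 3-acetate. The one new stereocentre, C4 of ring C, should be set 4α (3,4-trans) by this neighbouring-group participation, reinforced by the equatorial 3-substituent, while C2 and C3 are untouched. The step needs site selectivity among three aryl C–H positions and chain-length control: C8 of ring D lies between O1 and one benzyloxy group, whereas C6 of rings D and G lie between two benzyloxy groups and C8 of ring G is already substituted, and the 8-bromo cap on ring A prevents 9 and the product from reacting on as C8 nucleophiles. Catalytic acid at low temperature should leave the existing interflavan bond of 14 intact.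

**Step 10**
Reactants: 15 the protected trimer diacetate
Product: 16 benzylated 8-bromo trimer (three free 3-OH groups)
Conditions: NaOMe (cat.), MeOH–THF, rt → 40 °C
Reagents that add atoms: none
Why: Zemplén transesterification should remove both hindered secondary acetates, since benzyl ethers, the aryl bromide and the C4 centres are inert to methoxide.

**Step 11**
Reactants: 16 the benzylated bromo trimer
Product: 17 target
Conditions: H2 (1 atm), Pd(OH)2/C, Et3N (1.5 equiv), THF–MeOH–H2O, rt; filtration under Ar, lyophilisation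
Reagents that add atoms: none
Why: Heterogeneous catalytic hydrogenolysis should cleave all fourteen benzyl ethers and the C8–Br bond (hydrodehalogenation) in one operation, with Et3N trapping HBr so that the acid-labile interflavan bonds survive and no stereocentre is touched.

**Compound list**
1 | (+)-catechin, (2R,3S) | Oc1cc(O)c2c(c1)O[C@H](c1ccc(O)c(O)c1)[C@@H](O)C2 | starting material
2 | benzyl bromide | BrCc1ccccc1 | starting material
3 | 5,7,3',4'-tetra-O-benzyl-(+)-catechin | c1ccccc1COc1cc(OCc3ccccc3)c2c(c1)O[C@H](c1ccc(OCc3ccccc3)c(OCc3ccccc3)c1)[C@@H](O)C2 | intermediate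
4 | N-bromosuccinimide | O=C1CCC(=O)N1Br | starting material
5 | 8-bromo-5,7,3',4'-tetra-O-benzylcatechin | c1ccccc1COc1cc(OCc3ccccc3)c2c(c1Br)O[C@H](c1ccc(OCc3ccccc3)c(OCc3ccccc3)c1)[C@@H](O)C2 | intermediate
6 | 2-ethoxyethanol | CCOCCO | starting material
7 | (2R,3S,4S)-8-bromo-5,7,3',4'-tetra-O-benzyl-4-(2-ethoxyethoxy)catechin | c1ccccc1COc1cc(OCc3ccccc3)c2c(c1Br)O[C@H](c1ccc(OCc3ccccc3)c(OCc3ccccc3)c1)[C@@H](O)[C@H]2OCCOCC | intermediate
8 | acetic anhydride | CC(=O)OC(C)=O | starting material
9 | (2R,3S,4S)-3-O-acetyl-8-bromo-5,7,3',4'-tetra-O-benzyl-4-(2-ethoxyethoxy)catechin | c1ccccc1COc1cc(OCc3ccccc3)c2c(c1Br)O[C@H](c1ccc(OCc3ccccc3)c(OCc3ccccc3)c1)[C@@H](OC(C)=O)[C@H]2OCCOCC | intermediate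
10 | (+)-gallocatechin, (2R,3S) | Oc1cc(O)c2c(c1)O[C@H](c1cc(O)c(O)c(O)c1)[C@@H](O)C2 | starting material
11 | 5,7,3',4',5'-penta-O-benzyl-(+)-gallocatechin | c1ccccc1COc1cc(OCc3ccccc3)c2c(c1)O[C@H](c1cc(OCc3ccccc3)c(OCc3ccccc3)c(OCc3ccccc3)c1)[C@@H](O)C2 | intermediate
12 | (2R,3S,4S)-5,7,3',4',5'-penta-O-benzyl-4-(2-ethoxyethoxy)gallocatechin | c1ccccc1COc1cc(OCc3ccccc3)c2c(c1)O[C@H](c1cc(OCc3ccccc3)c(OCc3ccccc3)c(OCc3ccccc3)c1)[C@@H](O)[C@H]2OCCOCC | intermediate
13 | (2R,3S,4S)-3-O-acetyl-5,7,3',4',5'-penta-O-benzyl-4-(2-ethoxyethoxy)gallocatechin | c1ccccc1COc1cc(OCc3ccccc3)c2c(c1)O[C@H](c1cc(OCc3ccccc3)c(OCc3ccccc3)c(OCc3ccccc3)c1)[C@@H](OC(C)=O)[C@H]2OCCOCC | intermediate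
14 | 3-O-acetyl-penta-O-benzylgallocatechin-(4α→8)-penta-O-benzylgallocatechin | c1ccccc1COc1cc(OCc3ccccc3)c2c(c1)O[C@H](c1cc(OCc3ccccc3)c(OCc3ccccc3)c(OCc3ccccc3)c1)[C@@H](OC(C)=O)[C@@H]2c1c(OCc3ccccc3)cc(OCc3ccccc3)c2c1O[C@H](c1cc(OCc3ccccc3)c(OCc3ccccc3)c(OCc3ccccc3)c1)[C@@H](O)C2 | intermediate
15 | benzylated 8-bromo trimer diacetate | c1ccccc1COc1cc(OCc3ccccc3)c2c(c1Br)O[C@H](c1ccc(OCc3ccccc3)c(OCc3ccccc3)c1)[C@@H](OC(C)=O)[C@@H]2c1c(OCc3ccccc3)cc(OCc3ccccc3)c2c1O[C@H](c1cc(OCc3ccccc3)c(OCc3ccccc3)c(OCc3ccccc3)c1)[C@@H](OC(C)=O)[C@@H]2c1c(OCc3ccccc3)cc(OCc3ccccc3)c2c1O[C@H](c1cc(OCc3ccccc3)c(OCc3ccccc3)c(OCc3ccccc3)c1)[C@@H](O)C2 | intermediate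
16 | benzylated 8-bromo trimer | c1ccccc1COc1cc(OCc3ccccc3)c2c(c1Br)O[C@H](c1ccc(OCc3ccccc3)c(OCc3ccccc3)c1)[C@@H](O)[C@@H]2c1c(OCc3ccccc3)cc(OCc3ccccc3)c2c1O[C@H](c1cc(OCc3ccccc3)c(OCc3ccccc3)c(OCc3ccccc3)c1)[C@@H](O)[C@@H]2c1c(OCc3ccccc3)cc(OCc3ccccc3)c2c1O[C@H](c1cc(OCc3ccccc3)c(OCc3ccccc3)c(OCc3ccccc3)c1)[C@@H](O)C2 | intermediate
17 | target | Oc1cc(O)c2c(c1)O[C@H](c1ccc(O)c(O)c1)[C@@H](O)[C@@H]2c1c(O)cc(O)c2c1O[C@H](c1cc(O)c(O)c(O)c1)[C@@H](O)[C@@H]2c1c(O)cc(O)c2c1O[C@H](c1cc(O)c(O)c(O)c1)[C@@H](O)C2 | target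

Total step count: 11
Longest linear sequence: 7 steps (steps 5–11 from (+)-gallocatechin 10; the catechin branch, steps 1–4 and 9–11, is equally long)

**Steps most likely to fail**

Step 9. The cation from 9 may attack C6 of ring D or ring G instead of C8 of ring D, the 4α selectivity may erode, or the Lewis acid may cleave the existing interflavan bond of 14.

Step 8. The cation from the uncapped electrophile 13 may be captured by C8 of ring D of the product 14, or of 13 itself, instead of by 11, leading to oligomerisation. The fallback caps the electrophile and uncaps after coupling. It sets out from 13 and returns at 14. Bromination of 13 with NBS in CH2Cl2 at −78 °C should give 3-O-acetyl-8-bromo-5,7,3',4',5'-penta-O-benzyl-4-(2-ethoxyethoxy)gallocatechin F1. Equimolar coupling of F1 with 11 (Me3SiOTf cat., −78 °C) should give the 8-bromo dimer F2, which cannot grow further at C8. Radical hydrodebromination of F2 with Bu3SnH and AIBN (cat.) in toluene at 90 °C leaves benzyl ethers, the acetate and the free 3-OH untouched and should give 14.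

Step 5. The pyrogallol phenoxides of ring B may be oxidised under basic conditions, and C-benzylation may compete before O-benzylation is complete. The fallback masks the phenols first. It sets out from 10 and returns at 11. Peracetylation (Ac2O, pyridine, rt) should give (+)-gallocatechin 3,5,7,3',4',5'-hexaacetate F3. One-pot methanolysis and benzylation of F3 (BnBr, K2CO3, MeOH 10 equiv, DMF, rt, Ar) unmasks each phenoxide only as it is alkylated, so free pyrogallol never accumulates. The aliphatic 3-acetate is methanolysed in the same pot and the 3-OH is not alkylated by K2CO3, which should give 11.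

**Further compounds**
F1 | step 8 | (2R,3S,4S)-3-O-acetyl-8-bromo-5,7,3',4',5'-penta-O-benzyl-4-(2-ethoxyethoxy)gallocatechin | c1ccccc1COc1cc(OCc3ccccc3)c2c(c1Br)O[C@H](c1cc(OCc3ccccc3)c(OCc3ccccc3)c(OCc3ccccc3)c1)[C@@H](OC(C)=O)[C@H]2OCCOCC
F2 | step 8 | 3-O-acetyl-8-bromo-penta-O-benzylgallocatechin-(4α→8)-penta-O-benzylgallocatechin | c1ccccc1COc1cc(OCc3ccccc3)c2c(c1Br)O[C@H](c1cc(OCc3ccccc3)c(OCc3ccccc3)c(OCc3ccccc3)c1)[C@@H](OC(C)=O)[C@@H]2c1c(OCc3ccccc3)cc(OCc3ccccc3)c2c1O[C@H](c1cc(OCc3ccccc3)c(OCc3ccccc3)c(OCc3ccccc3)c1)[C@@H](O)C2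
F3 | step 5 | (+)-gallocatechin 3,5,7,3',4',5'-hexaacetate | CC(=O)Oc1cc(OC(C)=O)c2c(c1)O[C@H](c1cc(OC(C)=O)c(OC(C)=O)c(OC(C)=O)c1)[C@@H](OC(C)=O)C2
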